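Ring A of the flavone carries oxygen on five adjacent carbons, C5, C6, C7, C8 and C8a. The route therefore builds ring A last: C5–C8 come from a squarate, and C4a/C8a are C5/C6 of a preformed 2-aryl-γ-pyranone (rings B and C). Heating a 4-methoxy-4-(pyranon-5-yl)cyclobutenone opens the four-membered ring to a vinylketene that closes onto pyranone C6, forming the C8–C8a bond and the fully oxygenated arene in one operation. The precursor is a squarate adduct carrying tert-butoxy (future C7), methoxy (C6) and a methylated carbinol (C5), so the free C8 hydroxyl and the two masked hydroxyls are already differentiated.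

Key step: step 8

Remark: iodo enone 2 is drawn as its Z isomer; the E isomer would serve equally, because this double-bond geometry is lost when ring C closes in step 3.

Step 1
Reactants: 1 (E)-4-methoxybut-3-en-2-one
Product: 2 (3Z)-3-iodo-4-methoxybut-3-en-2-one
Conditions: I2, pyridine/CH2Cl2, 0 °C to rt, dark
Reagents that add atoms: iodine, II
Why: The α-carbon of the β-methoxy enone is its only nucleophilic carbon, so pyridine-mediated α-iodination of the vinylogous ester should place iodine there, which fixes before ring C exists the carbon that will later carry the metal.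

Step 2
Reactants: 2 (3Z)-3-iodo-4-methoxybut-3-en-2-one; 3 3,4,5-trimethoxybenzoyl chloride
Product: 4 (4Z)-4-iodo-5-methoxy-1-(3,4,5-trimethoxyphenyl)pent-4-ene-1,3-dione (mainly as its enol)
Conditions: 2 (2 equiv), LiN(SiMe3)2 (2 equiv), THF, −78 °C; then 3 (1 equiv), −78 °C; aq. NH4Cl
Reagents that add atoms: none
Why: Kinetic deprotonation of the methyl ketone gives the cross-conjugated lithium enolate, which should undergo Claisen-type C-acylation by the aroyl chloride, the second equivalent of enolate taking up the acidic diketone proton so that double acylation is avoided.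

Step 3
Reactants: 4 (4Z)-4-iodo-5-methoxy-1-(3,4,5-trimethoxyphenyl)pent-4-ene-1,3-dione
Product: 5 5-iodo-2-(3,4,5-trimethoxyphenyl)-4H-pyran-4-one
Conditions: CF3CO2H (cat.), CH2Cl2, rt
Reagents that add atoms: none
Why: In this acid-catalysed addition–elimination ring closure the enol oxygen of the aryl ketone adds 6-endo to the methoxy-bearing enone carbon (oxa-Michael addition) and methanol is expelled, giving the γ-pyranone with iodine necessarily at C5.

Step 4
Reactants: 6 di-tert-butyl squarate
Product: 7 sodium 2-tert-butoxy-3,4-dioxocyclobut-1-en-1-olate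
Conditions: NaOH (1.0 equiv), THF/H2O, 0 °C to rt; evaporate, dry
Reagents that add atoms: sodium hydroxide, [Na+].[OH-]
Why: Hydroxide adds to one alkoxy-bearing carbon of the vinylogous diester and expels tert-butoxide (addition–elimination half-saponification of a squarate ester), and the resulting vinylogous carboxylate is too deactivated to lose the second ester group.

Step 5
Reactants: 7 sodium 2-tert-butoxy-3,4-dioxocyclobut-1-en-1-olate
Product: 8 3-tert-butoxy-4-methoxycyclobut-3-ene-1,2-dione
Conditions: MeOTf (1.1 equiv), MeCN, 0 °C to rt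
Reagents that add atoms: methyl trifluoromethanesulfonate, COS(=O)(=O)C(F)(F)F
Why: This is O-alkylation of the delocalised semisquarate anion by a hard methylating agent, and because the two oxygens that share the charge are equivalent by symmetry only one mixed diester can form.

Step 6
Reactants: 5 5-iodo-2-(3,4,5-trimethoxyphenyl)-4H-pyran-4-one; 8 3-tert-butoxy-4-methoxycyclobut-3-ene-1,2-dione
Product: 10 racemic 2-tert-butoxy-4-hydroxy-3-methoxy-4-[4-oxo-6-(3,4,5-trimethoxyphenyl)-4H-pyran-3-yl]cyclobut-2-en-1-one, via pyranon-3-ylmagnesium chloride·LiCl 9 (not isolated)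
Conditions: iPrMgCl·LiCl (1.05 equiv), THF, −40 °C; then cannulate into 8 (1.2 equiv), THF, −78 to −30 °C; aq. NH4Cl
Reagents that add atoms: none
Why: Iodine–magnesium exchange on the α-iodo-β-oxy enone (a known substrate class for turbo-Grignard exchange) gives alkenylmagnesium 9, kept at −40 °C or below to avoid β-alkoxide ring opening, and its Grignard 1,2-addition should take the squarate carbonyl beside the methoxy-bearing carbon, the other one being shielded by the neighbouring tert-butoxy group, forming the quaternary carbinol centre as a racemate.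

Step 7
Reactants: 10 racemic 2-tert-butoxy-4-hydroxy-3-methoxy-4-[4-oxo-6-(3,4,5-trimethoxyphenyl)-4H-pyran-3-yl]cyclobut-2-en-1-one
Product: 11 racemic 2-tert-butoxy-3,4-dimethoxy-4-[4-oxo-6-(3,4,5-trimethoxyphenyl)-4H-pyran-3-yl]cyclobut-2-en-1-one
Conditions: MeI, Ag2O, 4 Å MS, MeCN, rt, dark
Reagents that add atoms: iodomethane, CI
Why: Purdie methylation (silver oxide with iodomethane) etherifies the tertiary carbinol under near-neutral conditions that should leave the cyclobutenone, both enol ethers and the pyranone untouched, the centre staying racemic.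

Step 8
Reactants: 11 racemic 2-tert-butoxy-3,4-dimethoxy-4-[4-oxo-6-(3,4,5-trimethoxyphenyl)-4H-pyran-3-yl]cyclobut-2-en-1-one
Product: 14 7-tert-butoxy-8-hydroxy-5,6-dimethoxy-2-(3,4,5-trimethoxyphenyl)-4H-chromen-4-one, via (Z)-pyranonyl vinylketene 12 (not isolated), via 8aH-chromene-4,8-dione tautomer 13 (not isolated)
Conditions: toluene (0.01 M, degassed), 110 °C, Ar
Reagents that add atoms: none
Why: Heating drives a conrotatory four-electron ring opening of the cyclobutenone in which the donor methoxy group on the quaternary carbon rotates outward (torquoselectivity), so the pyranonyl group ends up cis to the ketene in vinylketene 12. The ketene C=C, the dimethoxy-substituted C=C and the pyranone C5=C6 bond then form a hexatriene that closes the six-membered ring A by a thermal disrotatory six-electron electrocyclisation, joining the ketene carbon (C8) to pyranone C6 (C8a) and giving dienone 13. A proton shift from C8a to the C8 oxygen aromatises ring A; the transient C8a stereocentre and the racemic centre of 11 both disappear, so no stereocontrol is needed. The closest known reaction type is the Moore-type thermal ring expansion of squarate-derived 4-alkenyl- and 4-(hetero)aryl-4-alkoxycyclobutenones to phenols, with the pyranone C5=C6 bond playing the part of the alkenyl group. The selectivity needed is closure at pyranone C6 and not at the C4 carbonyl oxygen: only C6 completes a six-membered, aromatisable ring (the carbonyl oxygen would need a seven-membered ring), and the methyl ether on the quaternary carbon rules out trapping of the ketene by a free hydroxyl. Dilute, degassed toluene should limit ketene dimerisation, loss of isobutene and air oxidation of the electron-rich phenol, with refluxing xylene held in reserve if ring opening is slow.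

Step 9
Reactants: 14 7-tert-butoxy-8-hydroxy-5,6-dimethoxy-2-(3,4,5-trimethoxyphenyl)-4H-chromen-4-one
Product: 15 7-tert-butoxy-5,6,8-trimethoxy-2-(3,4,5-trimethoxyphenyl)-4H-chromen-4-one
Conditions: MeI, K2CO3, DMF, rt to 40 °C, Ar
Reagents that add atoms: iodomethane, CI
Why: Williamson methylation of the only free phenol should be clean, since the tert-butyl ether, the methyl ethers and the pyranone are inert to K2CO3 and iodomethane.

Step 10
Reactants: 15 7-tert-butoxy-5,6,8-trimethoxy-2-(3,4,5-trimethoxyphenyl)-4H-chromen-4-one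
Product: 16 5,7-dihydroxy-6,8-dimethoxy-2-(3,4,5-trimethoxyphenyl)-4H-chromen-4-one (5,7-dihydroxy-6,8,3',4',5'-pentamethoxyflavone)
Conditions: BCl3 (1 M in CH2Cl2, 4 equiv), CH2Cl2, −78 to 0 °C; then H2O, aq. NaHCO3
Reagents that add atoms: none
Why: BCl3 ionises the tert-butyl aryl ether and, through the six-membered boron chelate with the C4 carbonyl, demethylates only the peri C5 methoxy group (chelation-controlled Lewis acid ether cleavage), so the non-chelated methyl ethers at C6, C8, C3', C4' and C5' should survive at low temperature.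

Compound list
1 | (E)-4-methoxybut-3-en-2-one | CO/C=C/C(C)=O | starting material
2 | (3Z)-3-iodo-4-methoxybut-3-en-2-one | CO/C=C(\I)C(C)=O | intermediate
3 | 3,4,5-trimethoxybenzoyl chloride | COc1cc(C(=O)Cl)cc(OC)c1OC | starting material
4 | (4Z)-4-iodo-5-methoxy-1-(3,4,5-trimethoxyphenyl)pent-4-ene-1,3-dione | COc1cc(C(=O)CC(=O)/C(I)=C/OC)cc(OC)c1OC | intermediate
5 | 5-iodo-2-(3,4,5-trimethoxyphenyl)-4H-pyran-4-one | COc1cc(C2=CC(=O)C(I)=CO2)cc(OC)c1OC | intermediate
6 | di-tert-butyl squarate (3,4-di-tert-butoxycyclobut-3-ene-1,2-dione) | CC(C)(C)OC1=C(OC(C)(C)C)C(=O)C1=O | starting material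
7 | sodium 2-tert-butoxy-3,4-dioxocyclobut-1-en-1-olate | CC(C)(C)OC1=C([O-])C(=O)C1=O.[Na+] | intermediate
8 | 3-tert-butoxy-4-methoxycyclobut-3-ene-1,2-dione | COC1=C(OC(C)(C)C)C(=O)C1=O | intermediate
9 | [4-oxo-6-(3,4,5-trimethoxyphenyl)-4H-pyran-3-yl]magnesium chloride·LiCl | COc1cc(C2=CC(=O)C([Mg]Cl)=CO2)cc(OC)c1OC.[Li+].[Cl-] | intermediate
10 | racemic 2-tert-butoxy-4-hydroxy-3-methoxy-4-[4-oxo-6-(3,4,5-trimethoxyphenyl)-4H-pyran-3-yl]cyclobut-2-en-1-one | O=C1C(OC(C)(C)C)=C(OC)C1(O)C1=COC(c2cc(OC)c(OC)c(OC)c2)=CC1=O | intermediate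
11 | racemic 2-tert-butoxy-3,4-dimethoxy-4-[4-oxo-6-(3,4,5-trimethoxyphenyl)-4H-pyran-3-yl]cyclobut-2-en-1-one | O=C1C(OC(C)(C)C)=C(OC)C1(OC)C1=COC(c2cc(OC)c(OC)c(OC)c2)=CC1=O | intermediate
12 | (3Z)-2-tert-butoxy-3,4-dimethoxy-4-[4-oxo-6-(3,4,5-trimethoxyphenyl)-4H-pyran-3-yl]buta-1,3-dien-1-one | O=C=C(OC(C)(C)C)/C(OC)=C(/OC)C1=COC(c2cc(OC)c(OC)c(OC)c2)=CC1=O | intermediate
13 | racemic 7-tert-butoxy-5,6-dimethoxy-2-(3,4,5-trimethoxyphenyl)-8aH-chromene-4,8-dione | O=C1C(OC(C)(C)C)=C(OC)C(OC)=C2C(=O)C=C(c3cc(OC)c(OC)c(OC)c3)OC12 | intermediate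
14 | 7-tert-butoxy-8-hydroxy-5,6-dimethoxy-2-(3,4,5-trimethoxyphenyl)-4H-chromen-4-one | COc1cc(-c2cc(=O)c3c(OC)c(OC)c(OC(C)(C)C)c(O)c3o2)cc(OC)c1OC | intermediate
15 | 7-tert-butoxy-5,6,8-trimethoxy-2-(3,4,5-trimethoxyphenyl)-4H-chromen-4-one | COc1cc(-c2cc(=O)c3c(OC)c(OC)c(OC(C)(C)C)c(OC)c3o2)cc(OC)c1OC | intermediate
16 | 5,7-dihydroxy-6,8-dimethoxy-2-(3,4,5-trimethoxyphenyl)-4H-chromen-4-one | COc1cc(-c2cc(=O)c3c(O)c(OC)c(O)c(OC)c3o2)cc(OC)c1OC | target

Total step count: 10. Longest linear sequence: 8 steps (steps 1, 2, 3, 6, 7, 8, 9, 10).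

Steps most likely to fail

Step 8. The vinylketene may be consumed before it closes: by dimerisation, by loss of isobutene from the tert-butoxy-substituted ketene, or by attack of the basic pyranone carbonyl oxygen. The electron-rich phenol may also oxidise in air. The fallback sets out from 3 and returns at 16; it takes ring A from a commercial arene and adds the 6- and 8-methoxy groups last. The polyanion of commercial 2,4,6-trihydroxyacetophenone (LiN(SiMe3)2 in excess, THF, −78 °C to rt) is C-aroylated by 3 to give 1-(2,4,6-trihydroxyphenyl)-3-(3,4,5-trimethoxyphenyl)propane-1,3-dione F1. Cyclodehydration (H2SO4 in AcOH, 95 °C) should give 5,7-dihydroxy-2-(3,4,5-trimethoxyphenyl)-4H-chromen-4-one F2. N-Bromosuccinimide (2 equiv, DMF, 0 °C) should brominate the phloroglucinol-type ring A at C6 and C8 to give 6,8-dibromo-5,7-dihydroxy-2-(3,4,5-trimethoxyphenyl)-4H-chromen-4-one F3. Copper-mediated methoxide exchange (NaOMe, CuBr, MeOH/DMF, reflux) would then give 16.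

Step 6. Site selectivity of the carbonyl addition may be poor: attack at the carbonyl beside the tert-butoxy-bearing carbon would finally place the free hydroxyl at C6 instead of C7, and the metalated pyranone may also open by β-alkoxide elimination if it warms. The constitution of 10 should be settled by two-dimensional NMR or X-ray analysis before going on. The fallback sets out from 6 and 5 and returns at 11, and steps 4 and 5 fall away. Reagent 9, made as in step 6, is added to symmetrical di-tert-butyl squarate 6, whose carbonyls are equivalent, to give racemic 2,3-di-tert-butoxy-4-hydroxy-4-[4-oxo-6-(3,4,5-trimethoxyphenyl)-4H-pyran-3-yl]cyclobut-2-en-1-one F4. Methylation as in step 7 gives racemic 2,3-di-tert-butoxy-4-methoxy-4-[4-oxo-6-(3,4,5-trimethoxyphenyl)-4H-pyran-3-yl]cyclobut-2-en-1-one F5. Brief treatment with CF3CO2H (CH2Cl2, 0 °C) should first cleave the tert-butyl group of the vinylogous ester (on the carbon β to the ring carbonyl), giving racemic 2-tert-butoxy-3-hydroxy-4-methoxy-4-[4-oxo-6-(3,4,5-trimethoxyphenyl)-4H-pyran-3-yl]cyclobut-2-en-1-one F6. Tautomerism interchanges the two oxygen-bearing ring carbons of this vinylogous acid, and both flank the quaternary carbon, so O-methylation with Me3SiCHN2 (MeOH/toluene, 0 °C) can give only 11.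

Step 2. The enolate of the iodinated enone may be acylated on oxygen instead of carbon, or may lose iodine. The fallback sets out from 1 and 3 and returns at 5; it introduces the halogen after ring C is made. The lithium enolate of 1 is acylated by 3 under the conditions of step 2 to give (4E)-5-methoxy-1-(3,4,5-trimethoxyphenyl)pent-4-ene-1,3-dione F7. CF3CO2H in CH2Cl2 should close it to 2-(3,4,5-trimethoxyphenyl)-4H-pyran-4-one F8. Iodination with I2 and pyridine (CH2Cl2, rt) would then give 5; attack is expected at C5 because the pyridine-assisted pathway needs the unsubstituted C6 and C3 is shielded by the aryl group. The site of iodination must be confirmed, since attack at C3 or on the trimethoxyphenyl ring is the reason this order is not the first choice.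

Further compounds
F1 | step 8 | 1-(2,4,6-trihydroxyphenyl)-3-(3,4,5-trimethoxyphenyl)propane-1,3-dione | COc1cc(C(=O)CC(=O)c2c(O)cc(O)cc2O)cc(OC)c1OC
F2 | step 8 | 5,7-dihydroxy-2-(3,4,5-trimethoxyphenyl)-4H-chromen-4-one | COc1cc(-c2cc(=O)c3c(O)cc(O)cc3o2)cc(OC)c1OC
F3 | step 8 | 6,8-dibromo-5,7-dihydroxy-2-(3,4,5-trimethoxyphenyl)-4H-chromen-4-one | COc1cc(-c2cc(=O)c3c(O)c(Br)c(O)c(Br)c3o2)cc(OC)c1OC
F4 | step 6 | racemic 2,3-di-tert-butoxy-4-hydroxy-4-[4-oxo-6-(3,4,5-trimethoxyphenyl)-4H-pyran-3-yl]cyclobut-2-en-1-one | O=C1C(OC(C)(C)C)=C(OC(C)(C)C)C1(O)C1=COC(c2cc(OC)c(OC)c(OC)c2)=CC1=O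
F5 | step 6 | racemic 2,3-di-tert-butoxy-4-methoxy-4-[4-oxo-6-(3,4,5-trimethoxyphenyl)-4H-pyran-3-yl]cyclobut-2-en-1-one | O=C1C(OC(C)(C)C)=C(OC(C)(C)C)C1(OC)C1=COC(c2cc(OC)c(OC)c(OC)c2)=CC1=O
F6 | step 6 | racemic 2-tert-butoxy-3-hydroxy-4-methoxy-4-[4-oxo-6-(3,4,5-trimethoxyphenyl)-4H-pyran-3-yl]cyclobut-2-en-1-one | O=C1C(OC(C)(C)C)=C(O)C1(OC)C1=COC(c2cc(OC)c(OC)c(OC)c2)=CC1=O
F7 | step 2 | (4E)-5-methoxy-1-(3,4,5-trimethoxyphenyl)pent-4-ene-1,3-dione | COc1cc(C(=O)CC(=O)/C=C/OC)cc(OC)c1OC
F8 | step 2 | 2-(3,4,5-trimethoxyphenyl)-4H-pyran-4-one | COc1cc(C2=CC(=O)C=CO2)cc(OC)c1OC
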